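## Analysis of the target

The target is methyl 2-[(3S,6R)-6-[(6E)-hexadec-6-ene-4,15-diyn-1-yl]-6-methoxy-1,2-dioxan-3-yl]acetate (C24H36O5). Its core is a 1,2-dioxane ring O1–O2–C3–C4–C5–C6. C3 carries H and the CH2CO2Me arm and is a secondary peroxy carbon β to the ester carbonyl. C6 is a peroxyketal carbon: it carries O1, a methoxy group and the C16 chain (CH2)3–C≡C–CH=CH–(CH2)7–C≡CH. The two stereocentres are 1,4-related, with OMe cis to CH2CO2Me. In the chair the OMe is therefore axial (anomeric to O1) and both carbon substituents are equatorial, which is the more stable C6 epimer. C6 can exchange its methoxy group in acid through a cyclic peroxycarbenium ion, so only C3 needs absolute control and C6 can be derived from it. The sensitive groups are the O–O bond (reductants, low-valent metals, radicals), the C3–H and the ester α-CH2 (base causes Kornblum–DeLaMare fragmentation or E1cB ring opening, which would racemise C3), the ketal (acid), and the E-enyne and terminal alkyne (ozone, radicals, hydrometalation, copper/amine). The difficulty is twofold: few methods form a C–OO bond enantioselectively, and the usual peroxide sources (ozone, singlet oxygen, radical/O2 chemistry) either give no control at C3 or destroy the enyne.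

## Retrosynthetic reasoning

**26 ⇒ 22 (cut O1–C6 and C6–OMe).** The ring is opened at the peroxyketal carbon, not at C3, because the C6 configuration is the thermodynamic one and needs no reagent control. The precursor 22 is acyclic and already holds the whole side chain, the ester, the C3 stereocentre and the complete O–O unit, masked as an acyclic perketal. The forward reaction must unmask the hydroperoxide (23), close it onto the C6 ketone (24) and let the C6 epimers 25 and 26 equilibrate to 26 in one acid-triggered operation.

**22 ⇒ 21 ⇒ 20 (oxidation level of C1).** The ester is traced back to an aldehyde, because the enantioselective C–O bond formation chosen for C3 works on enals. The forward steps are a chlorite oxidation and an O-methylation that must leave the peroxide and the C3 centre alone.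

**20 ⇒ 16 + 19 (cut O2–C3).** The C3–O bond is made by conjugate addition of the masked hydroperoxide 19 to enal 16 under chiral secondary-amine (iminium) catalysis, which sets C3. Reagent 19 is chosen because its perketal carbon is the switch for the later relay to C6. No alkene-cleaving oxidant ever meets the enyne, so the full side chain can be in place before any peroxide exists.

**16 ⇒ 14 + 15, 14 ⇒ 13 (cut C2=C3).** The enal comes from a Wittig reaction of keto aldehyde 14 with ylide 15; 14 is stored as its dioxolane 13.

**13 ⇒ 7 + 12 (cut the C(sp)–C(sp2) bond of the enyne).** This is the convergent cut. The alkyne is made the electrophile (bromoalkyne 7) and the alkene the nucleophile (alkenylboronate 12), so the free terminal alkyne of 12 needs no protection.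

**7 ⇒ 6 ⇒ 3 + 5; 12 ⇒ 9 + 10; 19 ⇒ 17.** Ketone 6 comes from Weinreb amide 3 (from acid 1) and Grignard reagent 5 (from bromide 4). Boronate 12 comes from aldehyde 9 (from alcohol 8) and dihalomethylboronate 10 (through 11). Reagent 19 comes from alkene 17 (through 18).

## Alternatives that were turned down

**Alternative 1:** (textbook) Cut O2–C3 with the C6 peroxyketal already present. Forward: alkoxy-ozonolysis of a 1,1-disubstituted alkene gives methyl (2E)-6-hydroperoxy-6-methoxyundec-2-en-10-ynoate A1. Base-mediated 6-exo-trig oxa-Michael closure gives methyl 2-[6-methoxy-6-(pent-4-yn-1-yl)-1,2-dioxan-3-yl]acetate A2, and the enyne is then attached to the alkyne of A2 by Pd/Cu coupling. Turned down because: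
- A1 is racemic at C6 and an achiral base has no handle on the face of C3, so A2 is a racemate of cis/trans isomers.
- The single enantiomer would need a resolution, or an enantioselective hydroperoxide addition to an enoate, for which no catalyst class is established.
- Ozonolysis cannot coexist with the E-enyne, so the chain must be joined after the ring exists. That means metal catalysis and alkyne deprotection on a base-sensitive β-peroxy ester, and more steps.

**Alternative 2:** Cut the exocyclic C3–CH2 bond. Forward: 3-[(6E)-hexadec-6-ene-4,15-diyn-1-yl]-3,6-dimethoxy-1,2-dioxane A3 (from the 1,4-keto aldehyde and a peroxide source) is ionised with a Lewis acid at its acetal carbon. The cyclic peroxycarbenium ion is trapped by an acetate-derived silyl ketene acetal (Mukaiyama-type). Turned down because: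
- A3 has two ionisable centres, and the ketal carbon gives the tertiary, better-stabilised cation. C–C bond formation would occur there and erase the C6–OMe group.
- Even with perfect regiocontrol, C3 would only be set relative to a racemic and labile C6, so there is no absolute control.
- Chiral-anion control of a peroxycarbenium ion has no precedent.

**Alternative 3:** Cut C4–C5 and both C–O bonds (oxidative [2+2+2]). Forward: one-electron oxidation (anodic or photoredox) of enol ether (8E)-2-methoxyoctadeca-1,8-diene-6,17-diyne A4 gives a radical cation. Its β-carbon (C5) adds to the terminal carbon (C4) of a but-3-enoate ester, the C3 radical is trapped aerobically, and the peroxide closes on the oxocarbenium carbon to give racemic methyl 2-[6-[(6E)-hexadec-6-ene-4,15-diyn-1-yl]-6-methoxy-1,2-dioxan-3-yl]acetate A5 in one step. This is a union of two carbons of like polarity. Turned down because: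
- C3 arises from trapping of a free secondary radical, so it is racemic and beyond catalyst control.
- Cross-addition of the radical cation to an unactivated alkene competes with dimerisation.
- The radical cation and peroxyl radicals would attack the enyne and the propargylic C–H bonds.
- It is the shortest route, but it cannot deliver the single enantiomer.

Key step: step 13

Assumption: the sense of induction in step 10 is taken from the steric-shielding model of diarylprolinol silyl ether iminium ions (attack anti to the diaryl(silyloxy)methyl group), which assigns 3S to the (R)-catalyst; both catalyst enantiomers are commercial.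

## Steps

Step 1
Reactants: 1 hex-5-ynoic acid
Product: 3 N-methoxy-N-methylhex-5-ynamide, via acyl imidazole 2 (not isolated)
Conditions: CDI (1.1 equiv), CH2Cl2, rt; then MeNH(OMe)·HCl (1.2 equiv), rt
Reagents that add atoms: N,O-dimethylhydroxylamine hydrochloride, CNOC.Cl
Why: Weinreb amide formation through the acyl imidazole; the neutral conditions leave the terminal alkyne untouched.

Step 2
Reactants: 3 N-methoxy-N-methylhex-5-ynamide; 4 2-(2-bromoethyl)-1,3-dioxolane
Product: 6 1-(1,3-dioxolan-2-yl)oct-7-yn-3-one, via Grignard reagent 5 (not isolated)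
Conditions: 4, Mg, THF, 25–30 °C; then 3 added to 5 (2.3 equiv), THF, −10 → 0 °C; aq NH4Cl
Reagents that add atoms: none
Why: Weinreb ketone synthesis: the magnesium-chelated tetrahedral adduct stops the addition at the ketone stage. The first equivalent of 5 is spent on the acidic alkyne C–H, and 5 is made and used below 30 °C because it decomposes on warming.

Step 3
Reactants: 6 1-(1,3-dioxolan-2-yl)oct-7-yn-3-one
Product: 7 8-bromo-1-(1,3-dioxolan-2-yl)oct-7-yn-3-one
Conditions: NBS (1.1 equiv), AgNO3 (10 mol %), acetone, rt, dark
Reagents that add atoms: N-bromosuccinimide, O=C1CCC(=O)N1Br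
Why: Silver-catalysed electrophilic bromination of the terminal alkyne (via the silver acetylide) makes the alkyne the electrophilic partner for step 6; ketone and dioxolane are inert.

Step 4
Reactants: 8 dec-9-yn-1-ol
Product: 9 dec-9-ynal
Conditions: Dess–Martin periodinane (1.2 equiv), NaHCO3, CH2Cl2, 0 °C → rt
Reagents that add atoms: none
Why: Dess–Martin oxidation of a primary alcohol to the aldehyde without over-oxidation; the alkyne is inert.

Step 5
Reactants: 9 dec-9-ynal; 10 2-(dichloromethyl)-4,4,5,5-tetramethyl-1,3,2-dioxaborolane
Product: 12 4,4,5,5-tetramethyl-2-[(1E)-undec-1-en-10-yn-1-yl]-1,3,2-dioxaborolane, via diiodomethylboronate 11 (not isolated)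
Conditions: CrCl2 (8 equiv), LiI (4 equiv), THF, rt
Reagents that add atoms: none
Why: Takai–Utimoto chromium(II) olefination with a gem-dihalomethylboronate: iodide exchange gives 11, its gem-dichromium species adds to the aldehyde, and anti-elimination should give the (E)-alkenylboronate. Cr(II) tolerates the terminal alkyne and no base is present.

Step 6
Reactants: 7 8-bromo-1-(1,3-dioxolan-2-yl)oct-7-yn-3-one; 12 4,4,5,5-tetramethyl-2-[(1E)-undec-1-en-10-yn-1-yl]-1,3,2-dioxaborolane
Product: 13 (9E)-1-(1,3-dioxolan-2-yl)nonadec-9-ene-7,18-diyn-3-one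
Conditions: Pd(dppf)Cl2·CH2Cl2 (5 mol %), K3PO4 (3 equiv), THF/H2O (10:1), degassed, 40 °C
Reagents that add atoms: none
Why: Suzuki–Miyaura alkenyl–alkynyl coupling with retention of the E geometry of 12. Because the 1-bromoalkyne is the electrophile, neither copper nor amine is present, so the free C≡C–H of 12 should not be activated and needs no protecting group.

Step 7
Reactants: 13 (9E)-1-(1,3-dioxolan-2-yl)nonadec-9-ene-7,18-diyn-3-one
Product: 14 (10E)-4-oxoicos-10-ene-8,19-diynal
Conditions: 1 M aq HCl, THF, rt; used without storage
Reagents that add atoms: water, O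
Why: Acid hydrolysis of the dioxolane; dilute acid at room temperature is chosen so that the 1,4-keto aldehyde does not cyclodehydrate to a furan.

Step 8
Reactants: 14 (10E)-4-oxoicos-10-ene-8,19-diynal; 15 2-(triphenyl-λ5-phosphanylidene)acetaldehyde
Product: 16 (2E,12E)-6-oxodocosa-2,12-diene-10,21-diynal
Conditions: 15 (1.1 equiv), PhMe, 50 °C
Reagents that add atoms: none
Why: Wittig olefination with a stabilised formylmethylene ylide: it reacts with the aldehyde and not with the ketone and should give the E-enal; a small excess limits double homologation.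

Step 9
Reactants: 17 2,3-dimethylbut-2-ene
Product: 19 2-hydroperoxy-2-methoxypropane, via carbonyl oxide 18 (not isolated)
Conditions: O3, MeOH/CH2Cl2 (1:4), −78 °C; N2 purge; kept cold as a titrated solution
Reagents that add atoms: ozone, [O-][O+]=O; methanol, CO
Why: Criegee ozonolysis of a tetrasubstituted alkene in methanol: cycloreversion of the primary ozonide gives acetone and carbonyl oxide 18, which methanol traps as the α-methoxy hydroperoxide. As a low-molecular-weight peroxide, 19 is never concentrated to dryness.

Step 10
Reactants: 16 (2E,12E)-6-oxodocosa-2,12-diene-10,21-diynal; 19 2-hydroperoxy-2-methoxypropane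
Product: 20 (3S,12E)-3-[(2-methoxypropan-2-yl)peroxy]-6-oxodocos-12-ene-10,21-diynal
Conditions: (R)-2-{bis[3,5-bis(trifluoromethyl)phenyl](trimethylsilyloxy)methyl}pyrrolidine (10 mol %), 19 (1.5 equiv), toluene, 0 °C, dark
Reagents that add atoms: none
Why: Iminium-catalysed enantioselective conjugate addition of an α-alkoxyalkyl hydroperoxide to an aliphatic enal, a known organocatalytic peroxidation. The diaryl(silyloxy)methyl group shields one face of the E,s-trans iminium ion, so with the (R)-catalyst the oxygen should add to the face that gives 3S. The bulky tertiary peroxide, low temperature and absence of acid additive are meant to let the enamine protonate faster than it closes to an epoxide or attacks the C6 ketone.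

Step 11
Reactants: 20 (3S,12E)-3-[(2-methoxypropan-2-yl)peroxy]-6-oxodocos-12-ene-10,21-diynal
Product: 21 (3S,12E)-3-[(2-methoxypropan-2-yl)peroxy]-6-oxodocos-12-ene-10,21-diynoic acid
Conditions: NaClO2 (3 equiv), NaH2PO4/Na2HPO4 buffer (pH ≈ 5), 2-methylbut-2-ene (10 equiv), t-BuOH/H2O, 0 °C
Reagents that add atoms: sodium chlorite, [Na+].[O-]Cl=O
Why: Pinnick oxidation with an alkene scavenger for hypochlorite, so that enyne, alkyne and peroxide are spared. Buffering near pH 5 at 0 °C should keep the acid-labile perketal intact until the aldehyde is gone, and with no base present the peroxide cannot β-eliminate, so C3 is safe.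

Step 12
Reactants: 21 (3S,12E)-3-[(2-methoxypropan-2-yl)peroxy]-6-oxodocos-12-ene-10,21-diynoic acid
Product: 22 methyl (3S,12E)-3-[(2-methoxypropan-2-yl)peroxy]-6-oxodocos-12-ene-10,21-diynoate
Conditions: TMSCHN2 (1.2 equiv), PhMe/MeOH (4:1), 0 °C
Reagents that add atoms: trimethylsilyldiazomethane, C[Si](C)(C)C=[N+]=[N-]
Why: O-methylation of the carboxylic acid by diazomethane generated in the flask from TMSCHN2 and methanol; it is neutral and fast and leaves ketone, perketal and alkynes alone.

Step 13
Reactants: 22 methyl (3S,12E)-3-[(2-methoxypropan-2-yl)peroxy]-6-oxodocos-12-ene-10,21-diynoate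
Product: 26 methyl 2-[(3S,6R)-6-[(6E)-hexadec-6-ene-4,15-diyn-1-yl]-6-methoxy-1,2-dioxan-3-yl]acetate, via hydroperoxy keto ester 23 (not isolated), via hemiperketal 24 (not isolated), via C6 epimer 25 (not isolated)
Conditions: TsOH·H2O (10 mol %), HC(OMe)3 (2 equiv), MeOH, 0 °C → rt
Reagents that add atoms: methanol, CO
Why: Acid ionises the acyclic perketal at its acetone-derived carbon, releasing hydroperoxide 23 and 2,2-dimethoxypropane; the tethered OOH then adds to the C6 carbonyl (or its oxocarbenium ion) to give hemiperketal 24, whose ionisation to the endocyclic peroxycarbenium ion and capture by methanol gives the methyl peroxyketals 25 and 26. The closest known reaction types are the acid deprotection of 2-methoxyprop-2-yl peroxides to hydroperoxides and the cyclisation of γ-hydroperoxy ketones to 1,2-dioxan-3-ols followed by ketalisation in acidic methanol. The 1,2-dioxane closes by 6-exo-trig attack of the terminal peroxide oxygen on C6, forming the O1–C6 bond. C6 is set under thermodynamic control: 25 and 26 interconvert through the peroxycarbenium ion, and 26 alone has the methoxy group axial (anomeric stabilisation by O1) with the chain and the CH2CO2Me arm both equatorial. C3, set in step 10, is not touched, since no base is present and its C–O bond cannot ionise, so it relays the absolute configuration to C6. The step needs exchange at the two ketal carbons without heterolysis of the O–O bond; catalytic sulfonic acid at or below room temperature and the secondary nature of the hydroperoxide should secure this. Intramolecularity and the excess of methanol, which removes the acetone unit as its dimethyl ketal, should drive the transfer of the peroxide from the acyclic to the cyclic ketal. Ester, enyne and terminal alkyne are inert under these conditions, and any remaining 25 can be separated and resubjected.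

## Compound list

1 | hex-5-ynoic acid | C#CCCCC(=O)O | starting material
2 | 1-(1H-imidazol-1-yl)hex-5-yn-1-one | C#CCCCC(=O)n1ccnc1 | intermediate
3 | N-methoxy-N-methylhex-5-ynamide | C#CCCCC(=O)N(C)OC | intermediate
4 | 2-(2-bromoethyl)-1,3-dioxolane | BrCCC1OCCO1 | starting material
5 | [2-(1,3-dioxolan-2-yl)ethyl]magnesium bromide | Br[Mg]CCC1OCCO1 | intermediate
6 | 1-(1,3-dioxolan-2-yl)oct-7-yn-3-one | C#CCCCC(=O)CCC1OCCO1 | intermediate
7 | 8-bromo-1-(1,3-dioxolan-2-yl)oct-7-yn-3-one | BrC#CCCCC(=O)CCC1OCCO1 | intermediate
8 | dec-9-yn-1-ol | C#CCCCCCCCCO | starting material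
9 | dec-9-ynal | C#CCCCCCCCC=O | intermediate
10 | 2-(dichloromethyl)-4,4,5,5-tetramethyl-1,3,2-dioxaborolane | ClC(Cl)B1OC(C)(C)C(C)(C)O1 | starting material
11 | 2-(diiodomethyl)-4,4,5,5-tetramethyl-1,3,2-dioxaborolane | IC(I)B1OC(C)(C)C(C)(C)O1 | intermediate
12 | 4,4,5,5-tetramethyl-2-[(1E)-undec-1-en-10-yn-1-yl]-1,3,2-dioxaborolane | C#CCCCCCCC/C=C/B1OC(C)(C)C(C)(C)O1 | intermediate
13 | (9E)-1-(1,3-dioxolan-2-yl)nonadec-9-ene-7,18-diyn-3-one | C#CCCCCCCC/C=C/C#CCCCC(=O)CCC1OCCO1 | intermediate
14 | (10E)-4-oxoicos-10-ene-8,19-diynal | C#CCCCCCCC/C=C/C#CCCCC(=O)CCC=O | intermediate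
15 | 2-(triphenyl-λ5-phosphanylidene)acetaldehyde | O=CC=P(c1ccccc1)(c1ccccc1)c1ccccc1 | starting material
16 | (2E,12E)-6-oxodocosa-2,12-diene-10,21-diynal | C#CCCCCCCC/C=C/C#CCCCC(=O)CC/C=C/C=O | intermediate
17 | 2,3-dimethylbut-2-ene | CC(C)=C(C)C | starting material
18 | propan-2-one O-oxide (carbonyl oxide) | CC(C)=[O+][O-] | intermediate
19 | 2-hydroperoxy-2-methoxypropane | COC(C)(C)OO | intermediate
20 | (3S,12E)-3-[(2-methoxypropan-2-yl)peroxy]-6-oxodocos-12-ene-10,21-diynal | C#CCCCCCCC/C=C/C#CCCCC(=O)CC[C@@H](CC=O)OOC(C)(C)OC | intermediate
21 | (3S,12E)-3-[(2-methoxypropan-2-yl)peroxy]-6-oxodocos-12-ene-10,21-diynoic acid | C#CCCCCCCC/C=C/C#CCCCC(=O)CC[C@@H](CC(=O)O)OOC(C)(C)OC | intermediate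
22 | methyl (3S,12E)-3-[(2-methoxypropan-2-yl)peroxy]-6-oxodocos-12-ene-10,21-diynoate | C#CCCCCCCC/C=C/C#CCCCC(=O)CC[C@@H](CC(=O)OC)OOC(C)(C)OC | intermediate
23 | methyl (3S,12E)-3-hydroperoxy-6-oxodocos-12-ene-10,21-diynoate | C#CCCCCCCC/C=C/C#CCCCC(=O)CC[C@@H](CC(=O)OC)OO | intermediate
24 | methyl 2-[(3S)-6-[(6E)-hexadec-6-ene-4,15-diyn-1-yl]-6-hydroxy-1,2-dioxan-3-yl]acetate (both C6 epimers) | C#CCCCCCCC/C=C/C#CCCCC1(O)CC[C@@H](CC(=O)OC)OO1 | intermediate
25 | methyl 2-[(3S,6S)-6-[(6E)-hexadec-6-ene-4,15-diyn-1-yl]-6-methoxy-1,2-dioxan-3-yl]acetate | C#CCCCCCCC/C=C/C#CCCC[C@@]1(OC)CC[C@@H](CC(=O)OC)OO1 | intermediate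
26 | methyl 2-[(3S,6R)-6-[(6E)-hexadec-6-ene-4,15-diyn-1-yl]-6-methoxy-1,2-dioxan-3-yl]acetate | C#CCCCCCCC/C=C/C#CCCC[C@]1(OC)CC[C@@H](CC(=O)OC)OO1 | target

## Step count and risk

Total step count: 13. Longest linear sequence: 10 (steps 1, 2, 3, 6, 7, 8, 10, 11, 12, 13).

**Step 13 (key step).** The most likely failures are incomplete funnelling at C6, if the anomeric preference is not large enough, and slow acid-induced heterolysis of the O–O bond of the free hydroperoxide during a long equilibration. The fallback sets out from 22 and returns at 26.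
- The perketal alone is removed with aqueous acetic acid in THF, which should give hemiperketal 24 as an isolable epimer mixture.
- 24 is silylated (TMS-imidazole) to methyl 2-[(3S)-6-[(6E)-hexadec-6-ene-4,15-diyn-1-yl]-6-(trimethylsilyloxy)-1,2-dioxan-3-yl]acetate F1.
- F1 is treated with methoxytrimethylsilane and catalytic TMSOTf in CH2Cl2 at −78 °C (aprotic Noyori-type ketalisation).
- The C6–OMe bond is then formed by kinetic axial capture of the cyclic peroxycarbenium ion at low temperature instead of by equilibration in protic acid.

**Step 10.** Three processes threaten it: closure of the β-peroxy enamine onto the proximal peroxide oxygen with loss of the alkoxide (the epoxidation pathway of this catalyst class), aldol attack of the enamine on the C6 ketone, and insufficient facial selectivity with an aliphatic enal. The fallback gives up catalyst control, uses the amine-free closure and resolves at the end; it sets out from 14 and returns at 26.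
- Horner–Wadsworth–Emmons reaction of 14 (trimethyl phosphonoacetate, LiCl, DBU) gives methyl (2E,12E)-6-oxodocosa-2,12-diene-10,21-diynoate F2.
- Ketalisation (HC(OMe)3, PPTS, MeOH) gives methyl (2E,12E)-6,6-dimethoxydocosa-2,12-diene-10,21-diynoate F3.
- Acid-catalysed exchange with anhydrous ethereal H2O2 gives racemic methyl (2E,12E)-6-hydroperoxy-6-methoxydocosa-2,12-diene-10,21-diynoate F4.
- Intramolecular oxa-Michael addition (Et2NH, CF3CH2OH) and equilibration of C6 with TsOH in MeOH give racemic methyl 2-[(3S*,6R*)-6-[(6E)-hexadec-6-ene-4,15-diyn-1-yl]-6-methoxy-1,2-dioxan-3-yl]acetate F5.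
- Preparative HPLC on a chiral stationary phase separates F5 and delivers 26.

**Step 6.** Pd-mediated coupling of the free terminal alkyne of 12 with the bromoalkyne, homocoupling of 7 and protodeboronation may compete with transmetalation from boron. The fallback reverses the polarity of the partners and works without base; it sets out from 9 and 6 and returns at 13.
- Takai iodo-olefination of 9 (CHI3, CrCl2, THF) gives (1E)-1-iodoundec-1-en-10-yne F6.
- Stannylation of 6 with Bu3SnOMe (neat, 60 °C) gives 1-(1,3-dioxolan-2-yl)-8-(tributylstannyl)oct-7-yn-3-one F7.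
- Stille coupling of F6 with F7 (Pd2(dba)3, AsPh3, THF, rt) should give 13; the C≡C–H of F6 is not activated under these neutral conditions.

**Step 11.** Premature acid-induced loss of the perketal before the aldehyde is consumed would let the freed hydroperoxide close on the aldehyde, and residual hypochlorite could chlorinate the enyne. The fallback sets out from 20 and returns at 22. Direct oxidative esterification with PDC and MeOH in DMF oxidises the methyl hemiacetal under non-aqueous, nearly neutral conditions, so that 21 is bypassed and steps 11 and 12 become one.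

## Further compounds

F1 | step 13 | methyl 2-[(3S)-6-[(6E)-hexadec-6-ene-4,15-diyn-1-yl]-6-(trimethylsilyloxy)-1,2-dioxan-3-yl]acetate | C#CCCCCCCC/C=C/C#CCCCC1(O[Si](C)(C)C)CC[C@@H](CC(=O)OC)OO1
F2 | step 10 | methyl (2E,12E)-6-oxodocosa-2,12-diene-10,21-diynoate | C#CCCCCCCC/C=C/C#CCCCC(=O)CC/C=C/C(=O)OC
F3 | step 10 | methyl (2E,12E)-6,6-dimethoxydocosa-2,12-diene-10,21-diynoate | C#CCCCCCCC/C=C/C#CCCCC(OC)(OC)CC/C=C/C(=O)OC
F4 | step 10 | methyl (2E,12E)-6-hydroperoxy-6-methoxydocosa-2,12-diene-10,21-diynoate (racemic) | C#CCCCCCCC/C=C/C#CCCCC(OC)(OO)CC/C=C/C(=O)OC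
F5 | step 10 | methyl 2-[(3S*,6R*)-6-[(6E)-hexadec-6-ene-4,15-diyn-1-yl]-6-methoxy-1,2-dioxan-3-yl]acetate (racemate) | C#CCCCCCCC/C=C/C#CCCCC1(OC)CCC(CC(=O)OC)OO1
F6 | step 6 | (1E)-1-iodoundec-1-en-10-yne | C#CCCCCCCC/C=C/I
F7 | step 6 | 1-(1,3-dioxolan-2-yl)-8-(tributylstannyl)oct-7-yn-3-one | CCCC[Sn](CCCC)(CCCC)C#CCCCC(=O)CCC1OCCO1
F0 | step 11 | none | none
A1 | alternative 1 | methyl (2E)-6-hydroperoxy-6-methoxyundec-2-en-10-ynoate (racemic) | C#CCCCC(OC)(OO)CC/C=C/C(=O)OC
A2 | alternative 1 | methyl 2-[6-methoxy-6-(pent-4-yn-1-yl)-1,2-dioxan-3-yl]acetate (racemic, cis/trans) | C#CCCCC1(OC)CCC(CC(=O)OC)OO1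
A3 | alternative 2 | 3-[(6E)-hexadec-6-ene-4,15-diyn-1-yl]-3,6-dimethoxy-1,2-dioxane | C#CCCCCCCC/C=C/C#CCCCC1(OC)CCC(OC)OO1
A4 | alternative 3 | (8E)-2-methoxyoctadeca-1,8-diene-6,17-diyne | C=C(OC)CCCC#C/C=C/CCCCCCCC#C
A5 | alternative 3 | methyl 2-[6-[(6E)-hexadec-6-ene-4,15-diyn-1-yl]-6-methoxy-1,2-dioxan-3-yl]acetate (racemic mixture of diastereomers) | C#CCCCCCCC/C=C/C#CCCCC1(OC)CCC(CC(=O)OC)OO1
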